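Ring A is disconnected at C4a–C5 and C7–C8 after adding back two hydrogens: C5(CH3)–C6(OH)–C7(CH3) is the carbon chain of pentan-3-one, C8 with its methyl is an acetyl carbon, and C4a=C8a is then the enol ether double bond of a 6-acetyl-3,4-dihydro-2H-pyran.
Further cuts: acetyl–C8a; the pyran ring back to a C2 tertiary alcohol with C8a masked as an acetal; C1'–C2' and C3–C4 on either side of C2; C4'–C5' and C10'–C11' in the chain.
Forward: C5'–C13' from (S)-citronellyl bromide and a 2-methylallyl Grignard reagent; C2'–C4' by β-lactone opening; the chain joined to a C2 epoxide that already carries C3–C8a; then lactol, dihydropyran (pyran ring first), acetylation, annulation of ring A, dehydrogenation to the phenol.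
Stereochemistry: C8' from (S)-citronellyl bromide, C4' from (R)-β-butyrolactone with inversion, C2 from a Sharpless epoxidation of 2-methylprop-2-en-1-ol; no later step touches these centres, and the centres made in the annulation vanish on aromatisation.

Key step: step 13

Remarks on the chemistry: target locants (C2–C8a, C1'–C13') are used for all intermediates. Compounds 27–32 are carried as mixtures of diastereomers at C4a, C5 and C8a, which all become sp2 in step 15. The enantiomeric purity at C2 rests on step 7 and is expected to be high but not complete; recrystallisation of 13, if it crystallises, is the planned point for upgrading.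

Step 1
Reactants: 1 (S)-citronellyl bromide
Product: 2 (4S)-6-bromo-4-methylhexan-1-ol
Conditions: O3, CH2Cl2/MeOH, −78 °C; then NaBH4, −78 → 0 °C
Reagents that add atoms: ozone, [O-][O+]=O
Why: Ozonolysis of the only alkene with reductive NaBH4 work-up cuts the prenyl terminus down to the primary alcohol (C5') while the primary bromide and the existing stereocentre are untouched.

Step 2
Reactants: 2 (4S)-6-bromo-4-methylhexan-1-ol; 3 (2-methylprop-2-en-1-yl)magnesium chloride
Product: 4 (4R)-4,8-dimethylnon-8-en-1-ol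
Conditions: 3 (3 equiv), Li2CuCl4 (5 mol %), THF, −20 °C → rt; dilute HCl work-up
Reagents that add atoms: none
Why: Copper-catalysed cross-coupling of a primary alkyl bromide with an allylic Grignard reagent (Kochi type) installs the 2-methylallyl terminus C11'–C13' in one operation, the first equivalent of 3 merely turning the hydroxyl into an inert magnesium alkoxide.

Step 3
Reactants: 4 (4R)-4,8-dimethylnon-8-en-1-ol
Product: 5 (6R)-9-bromo-2,6-dimethylnon-1-ene
Conditions: CBr4, PPh3, CH2Cl2, 0 °C
Reagents that add atoms: carbon tetrabromide, BrC(Br)(Br)Br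
Why: Appel bromination converts the primary alcohol into the bromide under neutral conditions that leave the 1,1-disubstituted alkene alone.

Step 4
Reactants: 5 (6R)-9-bromo-2,6-dimethylnon-1-ene; 6 (R)-β-butyrolactone
Product: 8 (3R,7S)-3,7,11-trimethyldodec-11-enoic acid, via nonenylmagnesium bromide 7 (not isolated)
Conditions: Mg, THF; CuI (5 mol %), THF/Me2S, −30 °C, then 6; dilute HCl work-up
Reagents that add atoms: none
Why: Copper-catalysed Grignard opening of a β-lactone proceeds by SN2 attack at the oxygen-bearing β-carbon with inversion, so the (R)-lactone installs C4' with the (R) configuration and leaves C2' as a carboxyl group, a reaction established for 3-methylalkanoic acids of the isoprenoid series.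

Step 5
Reactants: 8 (3R,7S)-3,7,11-trimethyldodec-11-enoic acid
Product: 9 (3R,7S)-3,7,11-trimethyldodec-11-en-1-ol
Conditions: LiAlH4, Et2O, 0 °C → rt
Reagents that add atoms: none
Why: LiAlH4 reduction of the carboxylic acid to the primary alcohol affects neither the isolated alkene nor the two stereocentres.

Step 6
Reactants: 9 (3R,7S)-3,7,11-trimethyldodec-11-en-1-ol
Product: 10 (6S,10R)-12-bromo-2,6,10-trimethyldodec-1-ene
Conditions: CBr4, PPh3, CH2Cl2, 0 °C
Reagents that add atoms: carbon tetrabromide, BrC(Br)(Br)Br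
Why: A second Appel bromination gives the C2' bromide needed for Grignard formation, again without touching the alkene.

Step 7
Reactants: 11 2-methylprop-2-en-1-ol
Product: 13 [(2S)-2-methyloxiran-2-yl]methyl 4-methylbenzenesulfonate, via (R)-2-methylglycidol 12 (not isolated)
Conditions: Ti(OiPr)4 (5 mol %), D-(−)-diisopropyl tartrate (6 mol %), cumene hydroperoxide, 4 Å sieves, CH2Cl2, −20 °C; P(OMe)3; then TsCl, Et3N, DMAP (cat.), −10 °C
Reagents that add atoms: cumene hydroperoxide, CC(C)(OO)c1ccccc1; 4-methylbenzenesulfonyl chloride, Cc1ccc(cc1)S(Cl)(=O)=O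
Why: Sharpless asymmetric epoxidation with the D-(−)-tartrate ligand should deliver oxygen to the face that gives (R)-12, which sets C2 of the target, and tosylation in the same flask turns this water-soluble epoxy alcohol into an isolable sulfonate whose descriptor is S only because the CIP priorities change.

Step 8
Reactants: 13 [(2S)-2-methyloxiran-2-yl]methyl 4-methylbenzenesulfonate; 14 2-(2-bromoethyl)-1,3-dioxolane
Product: 17 2-{3-[(2S)-2-methyloxiran-2-yl]propyl}-1,3-dioxolane, via dioxolanylethylmagnesium bromide 15 (not isolated), via hydroxy tosylate 16 (not isolated)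
Conditions: 14, Mg, THF, 25 °C; CuI (10 mol %), 13, THF, −30 °C; then 2 M NaOH, MeOH, 20 °C
Reagents that add atoms: none
Why: Copper-catalysed Grignard opening of the glycidyl sulfonate takes place at the unhindered epoxide CH2 in preference to the neopentyl-type CH2OTs, and the tertiary alkoxide so formed then displaces tosylate in an intramolecular Williamson (3-exo-tet) closure, so the quaternary centre of 13 is carried unchanged into the new 2,2-disubstituted epoxide.

Step 9
Reactants: 10 (6S,10R)-12-bromo-2,6,10-trimethyldodec-1-ene; 17 2-{3-[(2S)-2-methyloxiran-2-yl]propyl}-1,3-dioxolane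
Product: 19 (4R,8R,12S)-1-(1,3-dioxolan-2-yl)-4,8,12,16-tetramethylheptadec-16-en-4-ol, via dodecenylmagnesium bromide 18 (not isolated)
Conditions: 10, Mg, THF; CuI (10 mol %), 17 (1.2 equiv), THF, −30 → 0 °C; H2O work-up
Reagents that add atoms: none
Why: Copper-catalysed Grignard opening of a 2,2-disubstituted epoxide occurs at its CH2 terminus, which forms C1'–C2' and releases the C2 tertiary alcohol with the configuration fixed in step 7, the acetal and the alkene being inert to the organometallic.

Step 10
Reactants: 19 (4R,8R,12S)-1-(1,3-dioxolan-2-yl)-4,8,12,16-tetramethylheptadec-16-en-4-ol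
Product: 20 (6R)-6-methyl-6-[(4R,8S)-4,8,12-trimethyltridec-12-en-1-yl]oxan-2-ol
Conditions: 1 M HCl, THF, 20 °C
Reagents that add atoms: water, O
Why: Acid-catalysed acetal hydrolysis frees the C8a aldehyde, which the C2 hydroxyl captures as the six-membered lactol (ring–chain tautomerism), under conditions too mild to ionise the tertiary centre or hydrate the alkene.

Step 11
Reactants: 20 (6R)-6-methyl-6-[(4R,8S)-4,8,12-trimethyltridec-12-en-1-yl]oxan-2-ol
Product: 22 (2R)-2-methyl-2-[(4R,8S)-4,8,12-trimethyltridec-12-en-1-yl]-3,4-dihydro-2H-pyran, via anomeric mesylate 21 (not isolated)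
Conditions: MsCl, Et3N, CH2Cl2, 0 °C → reflux
Reagents that add atoms: none
Why: Mesylation of the anomeric hydroxyl and elimination with Et3N, by way of the oxocarbenium ion and loss of the C4a proton, is the standard dehydration of 2-deoxy lactols to cyclic enol ethers and gives the pyran ring with its C4a=C8a double bond.

Step 12
Reactants: 22 (2R)-2-methyl-2-[(4R,8S)-4,8,12-trimethyltridec-12-en-1-yl]-3,4-dihydro-2H-pyran; 23 N-methoxy-N-methylacetamide
Product: 25 1-{(2R)-2-methyl-2-[(4R,8S)-4,8,12-trimethyltridec-12-en-1-yl]-3,4-dihydro-2H-pyran-6-yl}ethan-1-one, via 6-lithiodihydropyran 24 (not isolated)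
Conditions: (CH3)3CLi, THF/pentane, −78 → 0 °C; 23, −78 °C → rt; H2O work-up
Reagents that add atoms: none
Why: α-Lithiation of the cyclic enol ether at its oxygen-bearing vinylic carbon C8a followed by acylation with a Weinreb amide, whose chelated tetrahedral intermediate prevents over-addition, is the established route to 2-acyl dihydropyrans.

Step 13
Reactants: 25 1-{(2R)-2-methyl-2-[(4R,8S)-4,8,12-trimethyltridec-12-en-1-yl]-3,4-dihydro-2H-pyran-6-yl}ethan-1-one; 26 pentan-3-one
Product: 29 (2R)-2,5,7,8-tetramethyl-2-[(4R,8S)-4,8,12-trimethyltridec-12-en-1-yl]-2,3,4,4a,5,8a-hexahydro-6H-chromen-6-one, via 1,5-diketone 27 (not isolated), via ketol 28 (not isolated)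
Conditions: 26 (5 equiv), KOC(CH3)3 (0.3 equiv), (CH3)3COH/THF, 0 → 60 °C, argon
Reagents that add atoms: none
Why: Proposed new method: the potassium enolate of the symmetric ketone 26 adds in a Michael sense to C4a, the β-carbon of the 2-acyl enol ether 25, to give 1,5-diketone 27 (bond C4a–C5); proton transfer then places the enolate on the ethyl side (C7), which attacks the acetyl carbonyl C8 to give ketol 28 (bond C7–C8), and E1cB loss of water leaves the C7=C8 enone 29. The closest known reaction type is the Robinson annulation of 1-acetylcyclohexene, and of crotonaldehyde or methyl vinyl ketone, with dialkyl ketone enolates, the latter being the established entry from pentan-3-one to trimethylcyclohexenones; what is not documented is an acceptor whose α-carbon carries the ring oxygen, which makes C4a less electrophilic, and this is answered by equilibrating alkoxide conditions with excess 26 so that every reversible step drains through the irreversible dehydration. The six-membered carbocycle of ring A closes in a 6-(enolexo)-exo-trig aldol. The centres formed at C4a, C5 and C8a are under thermodynamic control only and need none, since all three become sp2 in step 15, while C2, C4' and C8' are not enolisable and lie outside the reacting array. The selectivity the step needs is regiochemical, closure from C7 onto C8 and not from the acetyl methyl onto C6: C8 is an unhindered carbonyl activated by the adjacent oxygen, C6 is flanked by the new branched C5, and only the C7-to-C8 mode ends in a tetrasubstituted conjugated enone, so equilibration funnels material to 29.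

Step 14
Reactants: 29 (2R)-2,5,7,8-tetramethyl-2-[(4R,8S)-4,8,12-trimethyltridec-12-en-1-yl]-2,3,4,4a,5,8a-hexahydro-6H-chromen-6-one
Product: 31 trimethyl({(2R)-2,5,7,8-tetramethyl-2-[(4R,8S)-4,8,12-trimethyltridec-12-en-1-yl]-3,4,4a,8a-tetrahydro-2H-chromen-6-yl}oxy)silane, via lithium dienolate 30 (not isolated)
Conditions: LiN(iPr)2, THF, −78 °C; Me3SiCl, Et3N, −78 → 0 °C; non-aqueous work-up
Reagents that add atoms: chlorotrimethylsilane, C[Si](C)(C)Cl
Why: Kinetic deprotonation of the enone at the α' carbon C5 with LiN(iPr)2 and O-silylation (silyl enol ether formation) gives the cross-conjugated 2-silyloxydiene required for the dehydrogenation, and should the extended dienol ether form instead it leads to the same phenol.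

Step 15
Reactants: 31 trimethyl({(2R)-2,5,7,8-tetramethyl-2-[(4R,8S)-4,8,12-trimethyltridec-12-en-1-yl]-3,4,4a,8a-tetrahydro-2H-chromen-6-yl}oxy)silane
Product: 33 (2R)-2,5,7,8-tetramethyl-2-[(4R,8S)-4,8,12-trimethyltridec-12-en-1-yl]-3,4-dihydro-2H-chromen-6-ol, via cyclohexadienone 32 (not isolated)
Conditions: Pd(OAc)2 (1.05 equiv), MeCN, 20 °C, argon
Reagents that add atoms: none
Why: Saegusa–Ito oxidation converts the silyl dienol ether through a palladium enolate at C5 and β-hydride elimination into the cross-conjugated dienone 32, which, having hydrogen at C8a, tautomerises at once to the phenol and thereby erases the centres at C4a, C5 and C8a.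

Compound list
1 | (S)-citronellyl bromide, (6S)-8-bromo-2,6-dimethyloct-2-ene | CC(C)=CCC[C@H](C)CCBr | starting material
2 | (4S)-6-bromo-4-methylhexan-1-ol | OCCC[C@H](C)CCBr | intermediate
3 | (2-methylprop-2-en-1-yl)magnesium chloride | C=C(C)C[Mg]Cl | starting material
4 | (4R)-4,8-dimethylnon-8-en-1-ol | OCCC[C@H](C)CCCC(C)=C | intermediate
5 | (6R)-9-bromo-2,6-dimethylnon-1-ene | BrCCC[C@H](C)CCCC(C)=C | intermediate
6 | (R)-β-butyrolactone, (4R)-4-methyloxetan-2-one | O=C1C[C@@H](C)O1 | starting material
7 | [(4R)-4,8-dimethylnon-8-en-1-yl]magnesium bromide | Br[Mg]CCC[C@H](C)CCCC(C)=C | intermediate (not isolated)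
8 | (3R,7S)-3,7,11-trimethyldodec-11-enoic acid | OC(=O)C[C@H](C)CCC[C@H](C)CCCC(C)=C | intermediate
9 | (3R,7S)-3,7,11-trimethyldodec-11-en-1-ol | OCC[C@H](C)CCC[C@H](C)CCCC(C)=C | intermediate
10 | (6S,10R)-12-bromo-2,6,10-trimethyldodec-1-ene | BrCC[C@H](C)CCC[C@H](C)CCCC(C)=C | intermediate
11 | 2-methylprop-2-en-1-ol | C=C(C)CO | starting material
12 | [(2R)-2-methyloxiran-2-yl]methanol, (R)-2-methylglycidol | OC[C@]1(C)CO1 | intermediate (not isolated)
13 | [(2S)-2-methyloxiran-2-yl]methyl 4-methylbenzenesulfonate | Cc1ccc(cc1)S(=O)(=O)OC[C@]1(C)CO1 | intermediate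
14 | 2-(2-bromoethyl)-1,3-dioxolane | BrCCC1OCCO1 | starting material
15 | [2-(1,3-dioxolan-2-yl)ethyl]magnesium bromide | Br[Mg]CCC1OCCO1 | intermediate (not isolated)
16 | (2S)-5-(1,3-dioxolan-2-yl)-2-hydroxy-2-methylpentyl 4-methylbenzenesulfonate | Cc1ccc(cc1)S(=O)(=O)OC[C@@](C)(O)CCCC1OCCO1 | intermediate (not isolated)
17 | 2-{3-[(2S)-2-methyloxiran-2-yl]propyl}-1,3-dioxolane | C[C@]1(CCCC2OCCO2)CO1 | intermediate
18 | [(3R,7S)-3,7,11-trimethyldodec-11-en-1-yl]magnesium bromide | Br[Mg]CC[C@H](C)CCC[C@H](C)CCCC(C)=C | intermediate (not isolated)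
19 | (4R,8R,12S)-1-(1,3-dioxolan-2-yl)-4,8,12,16-tetramethylheptadec-16-en-4-ol | C=C(C)CCC[C@@H](C)CCC[C@@H](C)CCC[C@@](C)(O)CCCC1OCCO1 | intermediate
20 | (6R)-6-methyl-6-[(4R,8S)-4,8,12-trimethyltridec-12-en-1-yl]oxan-2-ol (both anomers) | C=C(C)CCC[C@@H](C)CCC[C@@H](C)CCC[C@]1(C)CCCC(O)O1 | intermediate
21 | (6R)-6-methyl-6-[(4R,8S)-4,8,12-trimethyltridec-12-en-1-yl]oxan-2-yl methanesulfonate | C=C(C)CCC[C@@H](C)CCC[C@@H](C)CCC[C@]1(C)CCCC(OS(C)(=O)=O)O1 | intermediate (not isolated)
22 | (2R)-2-methyl-2-[(4R,8S)-4,8,12-trimethyltridec-12-en-1-yl]-3,4-dihydro-2H-pyran | C=C(C)CCC[C@@H](C)CCC[C@@H](C)CCC[C@]1(C)CCC=CO1 | intermediate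
23 | N-methoxy-N-methylacetamide | CC(=O)N(C)OC | starting material
24 | {(6R)-6-methyl-6-[(4R,8S)-4,8,12-trimethyltridec-12-en-1-yl]-5,6-dihydro-4H-pyran-2-yl}lithium | C=C(C)CCC[C@@H](C)CCC[C@@H](C)CCC[C@]1(C)CCC=C([Li])O1 | intermediate (not isolated)
25 | 1-{(2R)-2-methyl-2-[(4R,8S)-4,8,12-trimethyltridec-12-en-1-yl]-3,4-dihydro-2H-pyran-6-yl}ethan-1-one | C=C(C)CCC[C@@H](C)CCC[C@@H](C)CCC[C@]1(C)CCC=C(C(C)=O)O1 | intermediate
26 | pentan-3-one | CCC(=O)CC | starting material
27 | 2-{(6R)-2-acetyl-6-methyl-6-[(4R,8S)-4,8,12-trimethyltridec-12-en-1-yl]oxan-3-yl}pentan-3-one (diastereomers) | C=C(C)CCC[C@@H](C)CCC[C@@H](C)CCC[C@]1(C)CCC(C(C)C(=O)CC)C(C(C)=O)O1 | intermediate (not isolated)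
28 | (2R)-8-hydroxy-2,5,7,8-tetramethyl-2-[(4R,8S)-4,8,12-trimethyltridec-12-en-1-yl]octahydrochromen-6-one (diastereomers) | C=C(C)CCC[C@@H](C)CCC[C@@H](C)CCC[C@]1(C)CCC2C(C)C(=O)C(C)C(C)(O)C2O1 | intermediate (not isolated)
29 | (2R)-2,5,7,8-tetramethyl-2-[(4R,8S)-4,8,12-trimethyltridec-12-en-1-yl]-2,3,4,4a,5,8a-hexahydro-6H-chromen-6-one (diastereomers at C4a, C5, C8a) | C=C(C)CCC[C@@H](C)CCC[C@@H](C)CCC[C@]1(C)CCC2C(C)C(=O)C(C)=C(C)C2O1 | intermediate
30 | lithium (2R)-2,5,7,8-tetramethyl-2-[(4R,8S)-4,8,12-trimethyltridec-12-en-1-yl]-3,4,4a,8a-tetrahydro-2H-chromen-6-olate | C=C(C)CCC[C@@H](C)CCC[C@@H](C)CCC[C@]1(C)CCC2C(C)=C(O[Li])C(C)=C(C)C2O1 | intermediate (not isolated)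
31 | trimethyl({(2R)-2,5,7,8-tetramethyl-2-[(4R,8S)-4,8,12-trimethyltridec-12-en-1-yl]-3,4,4a,8a-tetrahydro-2H-chromen-6-yl}oxy)silane | C=C(C)CCC[C@@H](C)CCC[C@@H](C)CCC[C@]1(C)CCC2C(C)=C(O[Si](C)(C)C)C(C)=C(C)C2O1 | intermediate
32 | (2R)-2,5,7,8-tetramethyl-2-[(4R,8S)-4,8,12-trimethyltridec-12-en-1-yl]-2,3,4,8a-tetrahydro-6H-chromen-6-one | C=C(C)CCC[C@@H](C)CCC[C@@H](C)CCC[C@]1(C)CCC2=C(C)C(=O)C(C)=C(C)C2O1 | intermediate (not isolated)
33 | (2R)-2,5,7,8-tetramethyl-2-[(4R,8S)-4,8,12-trimethyltridec-12-en-1-yl]-3,4-dihydro-2H-chromen-6-ol | C=C(C)CCC[C@@H](C)CCC[C@@H](C)CCC[C@]1(C)CCc2c(C)c(O)c(C)c(C)c2O1 | target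

Total step count: 15.
Longest linear sequence: 13 steps (steps 1–6, then 9–15); steps 7–8 are a two-step branch that joins at step 9.

Steps most likely to fail

1. Step 13 (the proposed new method). The conjugate addition to C4a may be too slow because the ring oxygen donates into the enone, so that enolisation of the acetyl group, self-condensation of 25, or aldol closure in the wrong direction outruns the annulation. The fallback uses known chemistry and activates the acceptor with a Lewis acid in place of activating the donor with base; it sets out from 25 and 26 and returns at 29. Ketone 26 is converted with Me3SiCl, NaI and Et3N in MeCN into (Z)-trimethyl(pent-2-en-3-yloxy)silane F1. Mukaiyama–Michael addition of F1 to 25 under TiCl4 in CH2Cl2 at −78 °C, with the titanium chelated between the acetyl and ring oxygens, should give after aqueous work-up the 1,5-diketone 27, now isolated. A separate aldol condensation (KOH, MeOH, 50 °C) then closes ring A to 29.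

2. Step 15. Stoichiometric divalent palladium may also engage the 1,1-disubstituted alkene (double-bond migration, allylic oxidation) or oxidise the electron-rich phenol as it forms. The fallback replaces palladium by halogenation–elimination; it sets out from 31 and returns at 33. Bromination of 31 with N-bromosuccinimide in THF at −78 °C, where the silyl dienol ether is far more nucleophilic than the isolated alkene, should give the 5-bromo enone (2R)-5-bromo-2,5,7,8-tetramethyl-2-[(4R,8S)-4,8,12-trimethyltridec-12-en-1-yl]-2,3,4,4a,5,8a-hexahydro-6H-chromen-6-one F2. Dehydrobromination with Li2CO3 and LiBr in DMF under argon gives dienone 32, which tautomerises to 33 with no oxidant present.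

3. Step 11. Elimination of the activated lactol may stay incomplete, and the acid-sensitive enol ether may re-add water or unreacted lactol during isolation, giving acetal by-products. The fallback avoids the free enol ether and replaces steps 11 and 12; it sets out from 20 and returns at 25. Oxidation of 20 (TEMPO, PhI(OAc)2, CH2Cl2) gives the δ-lactone (6R)-6-methyl-6-[(4R,8S)-4,8,12-trimethyltridec-12-en-1-yl]oxan-2-one F3. Enolisation with KN(SiMe3)2 and trapping with (PhO)2P(O)Cl gives the ketene acetal phosphate (6R)-6-methyl-6-[(4R,8S)-4,8,12-trimethyltridec-12-en-1-yl]-5,6-dihydro-4H-pyran-2-yl diphenyl phosphate F4. Stille coupling with tributyl(1-ethoxyvinyl)stannane (Pd(PPh3)4, LiCl, THF, reflux) gives the diene (2R)-6-(1-ethoxyethenyl)-2-methyl-2-[(4R,8S)-4,8,12-trimethyltridec-12-en-1-yl]-3,4-dihydro-2H-pyran F5. Brief treatment with dilute HCl in THF at 0 °C hydrolyses the acyclic enol ether only, because the ring enol ether becomes acyl-deactivated, and gives 25.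

Further compounds
F1 | step 13 | (Z)-trimethyl(pent-2-en-3-yloxy)silane | C/C=C(\O[Si](C)(C)C)CC
F2 | step 15 | (2R)-5-bromo-2,5,7,8-tetramethyl-2-[(4R,8S)-4,8,12-trimethyltridec-12-en-1-yl]-2,3,4,4a,5,8a-hexahydro-6H-chromen-6-one | C=C(C)CCC[C@@H](C)CCC[C@@H](C)CCC[C@]1(C)CCC2C(C)(Br)C(=O)C(C)=C(C)C2O1
F3 | step 11 | (6R)-6-methyl-6-[(4R,8S)-4,8,12-trimethyltridec-12-en-1-yl]oxan-2-one | C=C(C)CCC[C@@H](C)CCC[C@@H](C)CCC[C@]1(C)CCCC(=O)O1
F4 | step 11 | (6R)-6-methyl-6-[(4R,8S)-4,8,12-trimethyltridec-12-en-1-yl]-5,6-dihydro-4H-pyran-2-yl diphenyl phosphate | C=C(C)CCC[C@@H](C)CCC[C@@H](C)CCC[C@]1(C)CCC=C(OP(=O)(Oc2ccccc2)Oc2ccccc2)O1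
F5 | step 11 | (2R)-6-(1-ethoxyethenyl)-2-methyl-2-[(4R,8S)-4,8,12-trimethyltridec-12-en-1-yl]-3,4-dihydro-2H-pyran | C=C(C)CCC[C@@H](C)CCC[C@@H](C)CCC[C@]1(C)CCC=C(C(=C)OCC)O1
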